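**Plan**

- Retrosynthesis: the O2–C3 enol-ether bond of the 1H-isochromene is cut first, which opens the pyran ring to the isomeric ynone alcohol 10. Then the C(=O)–C3 bond (acetylide plus Weinreb amide) and the C4–C4a bond (Sonogashira) are cut.
- Enabling feature: C3 is both the α-carbon of the aryl ketone and the oxygen-bearing enol-ether carbon, and C4 sits directly on aromatic C4a (no γ-hydrogen). This is the retron of a phosphine α-umpolung addition to a 3-aryl ynone, which reverses the innate 5-exo oxa-Michael closure at C4.
- Forward: the benzo ring is bought with CH2OH and Br in place (1). The alkyne is installed (steps 1–2), the 2,4-dimethoxybenzoyl group is joined (steps 3–4), and the pyran ring is closed last (step 5) by an atom-economic cycloisomerization, without protecting groups.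
- Stereochemistry: the target has no stereocentre. Its only stereo-element, the C3=C4 double bond, is endocyclic in the six-membered ring and is fixed by the ring closure.

Key step: step 5

Remark: compounds 1, 2, 5 and 6 are taken as catalogue chemicals; the phosphonium adducts of step 5 are catalyst-bound states of a catalytic cycle that never build up, so they are described in the Why line and carry no compound number.

**Route**

Step 1
Reactants: 1 (2-bromo-4,5-dimethoxyphenyl)methanol; 2 ethynyltrimethylsilane
Product: 3 {4,5-dimethoxy-2-[(trimethylsilyl)ethynyl]phenyl}methanol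
Conditions: Pd(PhCN)2Cl2 (3 mol %), P(t-Bu)3 (6 mol %), CuI (2 mol %), i-Pr2NH (2 equiv), dioxane, rt to 45 °C
Reagents that add atoms: none
Why: Sonogashira coupling, in which the bulky electron-rich phosphine lets zerovalent palladium insert into the electron-rich, ortho-substituted aryl bromide under mild conditions, the copper acetylide of 2 transmetalates, and the free benzylic alcohol is a spectator.

Step 2
Reactants: 3 {4,5-dimethoxy-2-[(trimethylsilyl)ethynyl]phenyl}methanol
Product: 4 (2-ethynyl-4,5-dimethoxyphenyl)methanol
Conditions: K2CO3 (0.2 equiv), MeOH, rt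
Reagents that add atoms: none
Why: Base-catalysed methanolysis of the alkynyl C–Si bond (protodesilylation) is fast at room temperature and should leave the benzylic alcohol, the aryl ethers and the unactivated alkyne untouched.

Step 3
Reactants: 5 2,4-dimethoxybenzoyl chloride; 6 N,O-dimethylhydroxylamine hydrochloride
Product: 7 N,2,4-trimethoxy-N-methylbenzamide
Conditions: Et3N (2.2 equiv), CH2Cl2, 0 °C to rt
Reagents that add atoms: none
Why: N-Acylation of the hydroxylamine, released from its salt by Et3N, by the acid chloride (Weinreb amide formation) has no competing site.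

Step 4
Reactants: 4 (2-ethynyl-4,5-dimethoxyphenyl)methanol; 7 N,2,4-trimethoxy-N-methylbenzamide
Product: 10 1-(2,4-dimethoxyphenyl)-3-[2-(hydroxymethyl)-4,5-dimethoxyphenyl]prop-2-yn-1-one, via dilithium alkoxide acetylide 8 (not isolated), via dilithium tetrahedral adduct 9 (not isolated)
Conditions: n-BuLi (2.1 equiv), THF, −78 °C; then 7 (1.1 equiv), −78 to 0 °C; inverse quench into cold 1 M HCl; crude 10 passed through a short pad of neutral silica and used at once
Reagents that add atoms: none
Why: Weinreb ketone synthesis, in which the second equivalent of n-BuLi forms the lithium acetylide beside the lithium alkoxide, the acetylide adds to the amide to give a chelated tetrahedral adduct that cannot over-add, and the inverse acidic quench protonates the alkoxide and the released N,O-dimethylhydroxylamine before either can add to the new ynone.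

Step 5
Reactants: 10 1-(2,4-dimethoxyphenyl)-3-[2-(hydroxymethyl)-4,5-dimethoxyphenyl]prop-2-yn-1-one
Product: 11 (6,7-dimethoxy-1H-isochromen-3-yl)(2,4-dimethoxyphenyl)methanone
Conditions: PPh3 (20 mol %), AcOH (0.5 equiv), NaOAc (0.5 equiv), toluene (0.05 M), 80 °C
Reagents that add atoms: none
Why: Proposed new method: PPh3 adds to the β-carbon (C4) of the ynone and AcOH protonates the allenolate at C3, so the resulting β-acyl vinylphosphonium turns C3 from the nucleophilic α-carbon of the ynone into the acceptor carbon and the ortho CH2OH oxygen adds there; C-protonation of the ylide at C4 and acetate-mediated E1cB loss of PPh3 across C3–C4 should then give the α-alkoxy enone and return the catalyst. The closest known reaction type is the phosphine-catalysed α-umpolung (anti-Michael) addition of N–H and phenolic O–H pronucleophiles to 3-aryl propiolates and aryl ynones under AcOH/NaOAc buffer, including the intramolecular closure of ortho-alkynoyl phenols to aurones; its use with an aliphatic benzylic alcohol tethered to the β-aryl group to close a 1H-isochromene is the untested part. The pyran ring closes by 6-endo-trig attack of oxygen on the vinylphosphonium, formally a 6-endo-dig anti-Michael hydroalkoxylation of the C3≡C4 alkyne. No stereocentre is formed and the C3=C4 bond is held cis in the ring. The step needs attack at C3 and not the innate 5-exo oxa-Michael attack at C4: C4 carries the aryl group and the phosphonium and is blocked, there is no γ-hydrogen to divert the adduct to an allene, and the acidic buffer keeps free alkoxide, the carrier of the base-chain 5-exo pathway, out of solution.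

**Compound list**

1 | (2-bromo-4,5-dimethoxyphenyl)methanol | COc1cc(CO)c(Br)cc1OC | starting material
2 | ethynyltrimethylsilane | C#C[Si](C)(C)C | starting material
3 | {4,5-dimethoxy-2-[(trimethylsilyl)ethynyl]phenyl}methanol | COc1cc(CO)c(C#C[Si](C)(C)C)cc1OC | intermediate
4 | (2-ethynyl-4,5-dimethoxyphenyl)methanol | COc1cc(CO)c(C#C)cc1OC | intermediate
5 | 2,4-dimethoxybenzoyl chloride | COc1ccc(C(=O)Cl)c(OC)c1 | starting material
6 | N,O-dimethylhydroxylamine hydrochloride | CNOC.Cl | starting material
7 | N,2,4-trimethoxy-N-methylbenzamide | COc1ccc(C(=O)N(C)OC)c(OC)c1 | intermediate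
8 | dilithium alkoxide acetylide of 4 | COc1cc(C[O-])c(C#[C-])cc1OC.[Li+].[Li+] | intermediate (not isolated)
9 | dilithium tetrahedral adduct of 8 and 7 (racemic at the new carbinol carbon) | COc1ccc(C([O-])(C#Cc2cc(OC)c(OC)cc2C[O-])N(C)OC)c(OC)c1.[Li+].[Li+] | intermediate (not isolated)
10 | 1-(2,4-dimethoxyphenyl)-3-[2-(hydroxymethyl)-4,5-dimethoxyphenyl]prop-2-yn-1-one | COc1ccc(C(=O)C#Cc2cc(OC)c(OC)cc2CO)c(OC)c1 | intermediate
11 | (6,7-dimethoxy-1H-isochromen-3-yl)(2,4-dimethoxyphenyl)methanone | COc1ccc(C(=O)C2=Cc3cc(OC)c(OC)cc3CO2)c(OC)c1 | target

**Totals**

Total step count: 5. Longest linear sequence: 4 steps (steps 1, 2, 4, 5); step 3 is a one-step side branch.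

**Steps most likely to fail**

Step 5 (proposed new method). The closure may go in the 5-exo sense, by oxa-Michael attack at C4 or by addition–elimination at the phosphonium-bearing carbon, or phosphine addition to the electron-rich ynone may be too slow. The fallback uses known chemistry, sets out from acid chloride 5 and comes back to the route at 11. The pyran ring is taken ready-made from commercial 6,7-dimethoxyisochroman-3-one (COc1cc2c(cc1OC)COC(=O)C2). Enolization with KN(SiMe3)2 and O-phosphorylation with diphenyl chlorophosphate (THF, −78 °C) should give the ketene acetal phosphate 6,7-dimethoxy-1H-isochromen-3-yl diphenyl phosphate F1. Pd(PPh3)4-catalysed exchange with Me3SnSnMe3 (LiCl, THF, 65 °C) should give (6,7-dimethoxy-1H-isochromen-3-yl)trimethylstannane F2. Stille acylation of F2 with 5 (PdCl2(PPh3)2 cat., toluene, 70 °C) should then give 11.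

Step 4. The released N,O-dimethylhydroxylamine may add to the ynone, the alkoxide may close 5-exo onto the ynone during the quench, or the second deprotonation may be incomplete. The fallback sets out from 4 and comes back at 10. Silylation of 4 (TBSCl, imidazole, DMF) should give tert-butyl[(2-ethynyl-4,5-dimethoxyphenyl)methoxy]dimethylsilane F3. Acyl Sonogashira coupling of F3 with 5 (PdCl2(PPh3)2, CuI, Et3N, THF, rt) should give 3-[2-({[tert-butyl(dimethyl)silyl]oxy}methyl)-4,5-dimethoxyphenyl]-1-(2,4-dimethoxyphenyl)prop-2-yn-1-one F4. Desilylation with HF·pyridine (THF, 0 °C), a non-basic fluoride source, should release 10 without base-induced oxa-Michael closure.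

Step 1. Oxidative addition into the electron-rich, ortho-substituted aryl bromide may be sluggish, so that oxidative homocoupling of 2 takes over. The fallback sets out from 1 and comes back at 4, so it also replaces step 2. Treatment of 1 with n-BuLi (2.2 equiv, THF, −78 °C; O-deprotonation, then bromine–lithium exchange) and DMF should give, after work-up, the ring-closed hydroxy aldehyde 5,6-dimethoxy-1,3-dihydro-2-benzofuran-1-ol F5. Seyferth–Gilbert homologation of this lactol with the Ohira–Bestmann reagent (K2CO3, MeOH, rt) should give 4 directly.

**Further compounds**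

F1 | step 5 | 6,7-dimethoxy-1H-isochromen-3-yl diphenyl phosphate | COc1cc2c(cc1OC)COC(OP(=O)(Oc1ccccc1)Oc1ccccc1)=C2
F2 | step 5 | (6,7-dimethoxy-1H-isochromen-3-yl)trimethylstannane | COc1cc2c(cc1OC)COC([Sn](C)(C)C)=C2
F3 | step 4 | tert-butyl[(2-ethynyl-4,5-dimethoxyphenyl)methoxy]dimethylsilane | COc1cc(CO[Si](C)(C)C(C)(C)C)c(C#C)cc1OC
F4 | step 4 | 3-[2-({[tert-butyl(dimethyl)silyl]oxy}methyl)-4,5-dimethoxyphenyl]-1-(2,4-dimethoxyphenyl)prop-2-yn-1-one | COc1ccc(C(=O)C#Cc2cc(OC)c(OC)cc2CO[Si](C)(C)C(C)(C)C)c(OC)c1
F5 | step 1 | 5,6-dimethoxy-1,3-dihydro-2-benzofuran-1-ol (racemic lactol) | COc1cc2c(cc1OC)C(O)OC2
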